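**Retrosynthetic overview**

1. The strategy rests on the 2,2-dimethyl-2H-pyran ring of the target (O1, C2 with its two methyl groups, C3=C4), fused to phloroglucinol ring B at C4a (carbon) and C8a (oxygen) beside the C8 aroyl group; these five carbons are a prenyl group folded onto its neighbouring phenol.
2. After removal of three MOM ethers from 19, the O1–C2 bond is disconnected (step 12) to diprenyl benzophenone 17, whose ring B prenyl group is dehydrogenated by DDQ and closed by oxa-6π electrocyclisation. The pyran is the only ring formed; rings A and B are bought.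
3. 17 comes from triol 16 by MOM protection of the one hydroxyl para to the ketone. 16 comes from ketone 15 by removal of three THP ethers, which are far more acid-labile than the ring A MOM ethers.
4. The aryl–carbonyl bond of 15 is made without Lewis acid, since acetal ethers and prenyl groups would not survive a Friedel–Crafts acylation: ring B aryllithium 13 adds to ring A aldehyde 8, and the carbinol is oxidised.
5. Both prenyl groups are installed by alkylating aryllithiums with prenyl bromide: on ring A at C2 through bromination and Br–Li exchange (from methyl 3,5-dihydroxybenzoate), on ring B by directed ortho-metalation of tris-THP phloroglucinol.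

Key step: step 12

Remark on the chemistry: the oxan-2-yl (THP) acetal carbons in 10–15 and the carbinol carbon of 14 form without stereocontrol, so these compounds are carried as stereoisomer mixtures and their SMILES carry no stereo labels. All of these centres are removed in steps 9 and 10, and the target has no stereocentre.

**Route**

Step 1
Reactants: 1 methyl 3,5-dihydroxybenzoate
Product: 2 methyl 3,5-bis(methoxymethoxy)benzoate
Conditions: MOMCl, DIPEA, CH2Cl2, 0 °C to rt
Reagents that add atoms: chloromethyl methyl ether, COCCl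
Why: O-alkylation of both phenols by the chloromethyl ether under amine base (MOM protection) should be clean because the ester is inert and the ring is too electron-poor for C-alkylation.

Step 2
Reactants: 2 methyl 3,5-bis(methoxymethoxy)benzoate
Product: 3 [3,5-bis(methoxymethoxy)phenyl]methanol
Conditions: LiAlH4, THF, 0 °C
Reagents that add atoms: none
Why: Hydride reduction of the ester to the primary benzylic alcohol, with the MOM acetals inert to LiAlH4.

Step 3
Reactants: 3 [3,5-bis(methoxymethoxy)phenyl]methanol
Product: 4 [2-bromo-3,5-bis(methoxymethoxy)phenyl]methanol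
Conditions: NBS (1.0 equiv), MeCN, 0 °C
Reagents that add atoms: N-bromosuccinimide, O=C1CCC(=O)N1Br
Why: Electrophilic aromatic bromination should go to C2 (C6 is equivalent), para to one acetal oxygen and ortho to the other, rather than to the more crowded C4 between the two oxygens, as is usual for 3,5-dialkoxybenzyl alcohols; one equivalent at 0 °C avoids the dibromide and sets free no acid that would touch the MOM groups.

Step 4
Reactants: 4 [2-bromo-3,5-bis(methoxymethoxy)phenyl]methanol; 5 1-bromo-3-methylbut-2-ene
Product: 7 [3,5-bis(methoxymethoxy)-2-(3-methylbut-2-enyl)phenyl]methanol, via dilithio alkoxide 6 (not isolated)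
Conditions: n-BuLi (2.2 equiv), THF, −78 °C; then 5, −78 °C to 0 °C; H2O
Reagents that add atoms: none
Why: The first equivalent of n-BuLi deprotonates the alcohol, the second effects bromine–lithium exchange faster than any ring deprotonation at −78 °C, and the aryllithium is alkylated by the allylic bromide at its primary carbon (SN2), giving the linear prenyl group while the lithium alkoxide stays inert at low temperature.

Step 5
Reactants: 7 [3,5-bis(methoxymethoxy)-2-(3-methylbut-2-enyl)phenyl]methanol
Product: 8 3,5-bis(methoxymethoxy)-2-(3-methylbut-2-enyl)benzaldehyde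
Conditions: MnO2 (excess), CH2Cl2, rt
Reagents that add atoms: none
Why: MnO2 oxidises the benzylic alcohol selectively to the aldehyde and leaves the trisubstituted alkene and the acetals untouched.

Step 6
Reactants: 9 phloroglucinol
Product: 10 1,3,5-tris(oxan-2-yloxy)benzene
Conditions: 3,4-dihydro-2H-pyran, PPTS (cat.), CH2Cl2/THF, rt
Reagents that add atoms: 3,4-dihydro-2H-pyran, C1=COCCC1
Why: Acid-catalysed addition of each phenolic hydroxyl to the enol ether (tetrahydropyranylation); PPTS is too weak an acid to drive C-alkylation of the ring, and the three acetal centres form without control.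

Step 7
Reactants: 10 1,3,5-tris(oxan-2-yloxy)benzene; 5 1-bromo-3-methylbut-2-ene
Product: 12 2-(3-methylbut-2-enyl)-1,3,5-tris(oxan-2-yloxy)benzene, via aryllithium 11 (not isolated)
Conditions: n-BuLi (1.1 equiv), THF, 0 °C; then 5, −78 °C to rt
Reagents that add atoms: none
Why: Directed ortho-metalation takes a ring hydrogen between two coordinating acetal oxygens (all three positions are equivalent), and SN2 alkylation of the aryllithium by the primary allylic bromide gives the mono-prenyl arene with unambiguous regiochemistry.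

Step 8
Reactants: 12 2-(3-methylbut-2-enyl)-1,3,5-tris(oxan-2-yloxy)benzene; 8 3,5-bis(methoxymethoxy)-2-(3-methylbut-2-enyl)benzaldehyde
Product: 14 [3,5-bis(methoxymethoxy)-2-(3-methylbut-2-enyl)phenyl][3-(3-methylbut-2-enyl)-2,4,6-tris(oxan-2-yloxy)phenyl]methanol, via aryllithium 13 (not isolated)
Conditions: n-BuLi (1.1 equiv), THF, 0 °C; then 8, −78 °C to 0 °C; H2O
Reagents that add atoms: none
Why: A second directed ortho-metalation takes the ring hydrogen between two acetal oxygens (C4 and C6 of 12 are equivalent), and the aryllithium adds 1,2 to the non-enolisable aldehyde; the new carbinol centre is racemic and is removed in step 9.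

Step 9
Reactants: 14 [3,5-bis(methoxymethoxy)-2-(3-methylbut-2-enyl)phenyl][3-(3-methylbut-2-enyl)-2,4,6-tris(oxan-2-yloxy)phenyl]methanol
Product: 15 [3,5-bis(methoxymethoxy)-2-(3-methylbut-2-enyl)phenyl][3-(3-methylbut-2-enyl)-2,4,6-tris(oxan-2-yloxy)phenyl]methanone
Conditions: (n-Pr4N)RuO4 (5 mol%), NMO, 4 Å MS, CH2Cl2, rt
Reagents that add atoms: none
Why: Ley–Griffith oxidation of the doubly benzylic secondary alcohol runs under neutral conditions, so the five acetals and both alkenes should survive.

Step 10
Reactants: 15 [3,5-bis(methoxymethoxy)-2-(3-methylbut-2-enyl)phenyl][3-(3-methylbut-2-enyl)-2,4,6-tris(oxan-2-yloxy)phenyl]methanone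
Product: 16 [3,5-bis(methoxymethoxy)-2-(3-methylbut-2-enyl)phenyl][2,4,6-trihydroxy-3-(3-methylbut-2-enyl)phenyl]methanone
Conditions: PPTS (cat.), MeOH, rt to 40 °C
Reagents that add atoms: none
Why: Acid-catalysed transacetalisation to methanol; THP acetals ionise to a ring-stabilised oxocarbenium ion far faster than the formaldehyde-derived MOM acetals, so only ring B is unmasked, and PPTS is too weak to cyclise the prenyl groups.

Step 11
Reactants: 16 [3,5-bis(methoxymethoxy)-2-(3-methylbut-2-enyl)phenyl][2,4,6-trihydroxy-3-(3-methylbut-2-enyl)phenyl]methanone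
Product: 17 [3,5-bis(methoxymethoxy)-2-(3-methylbut-2-enyl)phenyl][2,6-dihydroxy-4-(methoxymethoxy)-3-(3-methylbut-2-enyl)phenyl]methanone
Conditions: MOMCl (1.05 equiv), DIPEA, CH2Cl2, −20 °C to 0 °C
Reagents that add atoms: chloromethyl methyl ether, COCCl
Why: Selective O-alkylation of the 4'-hydroxyl, the most acidic phenol (para to the ketone) and the only one not hydrogen-bonded to the carbonyl; limiting the chloride to one equivalent should leave the two ortho hydroxyls free.

Step 12
Reactants: 17 [3,5-bis(methoxymethoxy)-2-(3-methylbut-2-enyl)phenyl][2,6-dihydroxy-4-(methoxymethoxy)-3-(3-methylbut-2-enyl)phenyl]methanone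
Product: 19 [3,5-bis(methoxymethoxy)-2-(3-methylbut-2-enyl)phenyl][7-hydroxy-5-(methoxymethoxy)-2,2-dimethyl-2H-chromen-8-yl]methanone, via o-quinone methide 18 (not isolated)
Conditions: DDQ (1.1 equiv), toluene, 80 °C
Reagents that add atoms: none
Why: DDQ complexes the electron-rich phenol and removes hydride (together with the phenolic proton) from the benzylic, allylic methylene of the ring B prenyl group next to the free 2'-hydroxyl, giving the vinylogous o-quinone methide 18, a 1-oxatriene. Thermal oxa-6π electrocyclisation of this dienone (disrotatory, six-membered, formally 6-endo) joins the carbonyl oxygen to the dimethyl-bearing terminus, forms the O1–C2 bond and restores aromaticity. This is the established quinone-mediated dehydrogenative cyclisation of o-prenylphenols to 2,2-dimethyl-2H-chromenes, also used on chelated acylphloroglucinols. No stereocentre arises because C2 carries two methyl groups. The regiochemistry (8-acyl, not 6-acyl chromene) is fixed because the other oxygen flanking this prenyl group, O4', is a MOM ether and cannot become a quinone methide carbonyl, while the 6'-hydroxyl has no prenyl neighbour. The ring A prenyl group should be spared because its neighbours (the ketone-bearing carbon and a MOM ether) offer no free hydroxyl, so only a high-energy benzylic cation could form there, and DDQ is held near one equivalent.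

Step 13
Reactants: 19 [3,5-bis(methoxymethoxy)-2-(3-methylbut-2-enyl)phenyl][7-hydroxy-5-(methoxymethoxy)-2,2-dimethyl-2H-chromen-8-yl]methanone
Product: 20 [3,5-dihydroxy-2-(3-methylbut-2-enyl)phenyl](5,7-dihydroxy-2,2-dimethyl-2H-chromen-8-yl)methanone
Conditions: 3 M aq. HCl, MeOH, 40 °C
Reagents that add atoms: none
Why: Acid-catalysed methanolysis of the three aryl MOM acetals under conditions mild enough that the chromene and the o-prenylphenol of ring A should not hydrate or cyclise.

**Compound list**

1 | methyl 3,5-dihydroxybenzoate | COC(=O)c1cc(O)cc(O)c1 | starting material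
2 | methyl 3,5-bis(methoxymethoxy)benzoate | COCOc1cc(OCOC)cc(C(=O)OC)c1 | intermediate
3 | [3,5-bis(methoxymethoxy)phenyl]methanol | COCOc1cc(CO)cc(OCOC)c1 | intermediate
4 | [2-bromo-3,5-bis(methoxymethoxy)phenyl]methanol | COCOc1cc(CO)c(Br)c(OCOC)c1 | intermediate
5 | 1-bromo-3-methylbut-2-ene (prenyl bromide) | CC(C)=CCBr | starting material
6 | lithium [2-lithio-3,5-bis(methoxymethoxy)phenyl]methanolate | [Li]OCc1cc(OCOC)cc(OCOC)c1[Li] | intermediate (not isolated)
7 | [3,5-bis(methoxymethoxy)-2-(3-methylbut-2-enyl)phenyl]methanol | CC(C)=CCc1c(CO)cc(OCOC)cc1OCOC | intermediate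
8 | 3,5-bis(methoxymethoxy)-2-(3-methylbut-2-enyl)benzaldehyde | CC(C)=CCc1c(C=O)cc(OCOC)cc1OCOC | intermediate
9 | phloroglucinol (benzene-1,3,5-triol) | Oc1cc(O)cc(O)c1 | starting material
10 | 1,3,5-tris(oxan-2-yloxy)benzene (mixture of diastereomers) | c1c(OC2CCCCO2)cc(OC2CCCCO2)cc1OC1CCCCO1 | intermediate
11 | [2,4,6-tris(oxan-2-yloxy)phenyl]lithium | [Li]c1c(OC2CCCCO2)cc(OC2CCCCO2)cc1OC1CCCCO1 | intermediate (not isolated)
12 | 2-(3-methylbut-2-enyl)-1,3,5-tris(oxan-2-yloxy)benzene (mixture of diastereomers) | CC(C)=CCc1c(OC2CCCCO2)cc(OC2CCCCO2)cc1OC1CCCCO1 | intermediate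
13 | [3-(3-methylbut-2-enyl)-2,4,6-tris(oxan-2-yloxy)phenyl]lithium | CC(C)=CCc1c(OC2CCCCO2)cc(OC2CCCCO2)c([Li])c1OC1CCCCO1 | intermediate (not isolated)
14 | [3,5-bis(methoxymethoxy)-2-(3-methylbut-2-enyl)phenyl][3-(3-methylbut-2-enyl)-2,4,6-tris(oxan-2-yloxy)phenyl]methanol (racemic carbinol, mixture of diastereomers) | CC(C)=CCc1c(OCOC)cc(OCOC)cc1C(O)c1c(OC2CCCCO2)cc(OC2CCCCO2)c(CC=C(C)C)c1OC1CCCCO1 | intermediate
15 | [3,5-bis(methoxymethoxy)-2-(3-methylbut-2-enyl)phenyl][3-(3-methylbut-2-enyl)-2,4,6-tris(oxan-2-yloxy)phenyl]methanone (mixture of diastereomers) | CC(C)=CCc1c(OCOC)cc(OCOC)cc1C(=O)c1c(OC2CCCCO2)cc(OC2CCCCO2)c(CC=C(C)C)c1OC1CCCCO1 | intermediate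
16 | [3,5-bis(methoxymethoxy)-2-(3-methylbut-2-enyl)phenyl][2,4,6-trihydroxy-3-(3-methylbut-2-enyl)phenyl]methanone | CC(C)=CCc1c(OCOC)cc(OCOC)cc1C(=O)c1c(O)cc(O)c(CC=C(C)C)c1O | intermediate
17 | [3,5-bis(methoxymethoxy)-2-(3-methylbut-2-enyl)phenyl][2,6-dihydroxy-4-(methoxymethoxy)-3-(3-methylbut-2-enyl)phenyl]methanone | CC(C)=CCc1c(OCOC)cc(OCOC)cc1C(=O)c1c(O)cc(OCOC)c(CC=C(C)C)c1O | intermediate
18 | 2-[3,5-bis(methoxymethoxy)-2-(3-methylbut-2-enyl)benzoyl]-3-hydroxy-5-(methoxymethoxy)-6-(3-methylbut-2-enylidene)cyclohexa-2,4-dien-1-one (alkylidene geometry not fixed) | CC(C)=CC=C1C(OCOC)=CC(O)=C(C(=O)c2cc(OCOC)cc(OCOC)c2CC=C(C)C)C1=O | intermediate (not isolated)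
19 | [3,5-bis(methoxymethoxy)-2-(3-methylbut-2-enyl)phenyl][7-hydroxy-5-(methoxymethoxy)-2,2-dimethyl-2H-chromen-8-yl]methanone | CC(C)=CCc1c(OCOC)cc(OCOC)cc1C(=O)c1c(O)cc(OCOC)c2c1OC(C)(C)C=C2 | intermediate
20 | [3,5-dihydroxy-2-(3-methylbut-2-enyl)phenyl](5,7-dihydroxy-2,2-dimethyl-2H-chromen-8-yl)methanone | CC(C)=CCc1c(O)cc(O)cc1C(=O)c1c(O)cc(O)c2c1OC(C)(C)C=C2 | target

**Step count**

Total steps: 13. Longest linear sequence: 11 steps (steps 1–5, then 8–13); the ring B branch (steps 6–7) joins at step 8.

**Steps most likely to fail, with fallbacks**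

Step 12 (key step). The hydroxyl that must take part is hydrogen-bonded to the ketone and sits on an acyl-deactivated ring, so hydride abstraction may be slow and give way to over-oxidation or to dehydrogenation at the ring A prenyl group. The fallback builds the pyran ring by condensation instead of dehydrogenation and sets out from 8 and 10. Lithiation of 10 (n-BuLi, THF, 0 °C, giving 11) and addition to 8 should give [3,5-bis(methoxymethoxy)-2-(3-methylbut-2-enyl)phenyl][2,4,6-tris(oxan-2-yloxy)phenyl]methanol F1. Oxidation with (n-Pr4N)RuO4/NMO should give the ketone [3,5-bis(methoxymethoxy)-2-(3-methylbut-2-enyl)phenyl][2,4,6-tris(oxan-2-yloxy)phenyl]methanone F2, and PPTS in MeOH should unmask [3,5-bis(methoxymethoxy)-2-(3-methylbut-2-enyl)phenyl](2,4,6-trihydroxyphenyl)methanone F3. One equivalent of MOMCl with DIPEA should then protect the para hydroxyl to give [3,5-bis(methoxymethoxy)-2-(3-methylbut-2-enyl)phenyl][2,6-dihydroxy-4-(methoxymethoxy)phenyl]methanone F4, whose C3' and C5' are equivalent. Heating F4 with 3-methylbut-2-enal and ethylenediammonium diacetate in toluene (Knoevenagel-type condensation at C3', loss of water to the same o-quinone methide 18, oxa-6π closure) should deliver 19, where the route is rejoined.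

Step 11. Alkylation may not stop at the para hydroxyl: a second MOM group on one of the ortho hydroxyls, or reaction at an ortho oxygen first, would give mixtures that are hard to separate. The fallback uses a bulky silyl group and sets out from 16. TBSCl (1.05 equiv) with imidazole in CH2Cl2 at 0 °C should silylate only the acidic, unchelated 4'-hydroxyl, and any silyl ether formed at a chelated ortho oxygen is hydrolysed on work-up; this gives [3,5-bis(methoxymethoxy)-2-(3-methylbut-2-enyl)phenyl][4-(tert-butyldimethylsilyloxy)-2,6-dihydroxy-3-(3-methylbut-2-enyl)phenyl]methanone F5. DDQ in toluene should cyclise it as in step 12 to [3,5-bis(methoxymethoxy)-2-(3-methylbut-2-enyl)phenyl][5-(tert-butyldimethylsilyloxy)-7-hydroxy-2,2-dimethyl-2H-chromen-8-yl]methanone F6. n-Bu4NF buffered with acetic acid in THF should then give [3,5-bis(methoxymethoxy)-2-(3-methylbut-2-enyl)phenyl](5,7-dihydroxy-2,2-dimethyl-2H-chromen-8-yl)methanone F7, and aqueous HCl in MeOH as in step 13 removes the two MOM ethers and returns to the route at 20.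

Step 8. Metalation of 12 may take place in part at the benzylic, allylic methylene of the prenyl group instead of the ring, or stay incomplete, so that little of the hindered carbinol forms. The fallback generates the same nucleophile by halogen–metal exchange and sets out from 12. NBS (1 equiv) in DMF at −20 °C should brominate the very electron-rich ring faster than the alkene, giving 2-bromo-4-(3-methylbut-2-enyl)-1,3,5-tris(oxan-2-yloxy)benzene F8. Bromine–lithium exchange with t-BuLi (2 equiv) in THF at −78 °C should then give aryllithium 13 regiospecifically and at a temperature where lateral metalation does not compete; addition of 8 returns to the route at 14.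

**Further compounds**

F1 | step 12 | [3,5-bis(methoxymethoxy)-2-(3-methylbut-2-enyl)phenyl][2,4,6-tris(oxan-2-yloxy)phenyl]methanol | CC(C)=CCc1c(OCOC)cc(OCOC)cc1C(O)c1c(OC2CCCCO2)cc(OC2CCCCO2)cc1OC1CCCCO1
F2 | step 12 | [3,5-bis(methoxymethoxy)-2-(3-methylbut-2-enyl)phenyl][2,4,6-tris(oxan-2-yloxy)phenyl]methanone | CC(C)=CCc1c(OCOC)cc(OCOC)cc1C(=O)c1c(OC2CCCCO2)cc(OC2CCCCO2)cc1OC1CCCCO1
F3 | step 12 | [3,5-bis(methoxymethoxy)-2-(3-methylbut-2-enyl)phenyl](2,4,6-trihydroxyphenyl)methanone | CC(C)=CCc1c(OCOC)cc(OCOC)cc1C(=O)c1c(O)cc(O)cc1O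
F4 | step 12 | [3,5-bis(methoxymethoxy)-2-(3-methylbut-2-enyl)phenyl][2,6-dihydroxy-4-(methoxymethoxy)phenyl]methanone | CC(C)=CCc1c(OCOC)cc(OCOC)cc1C(=O)c1c(O)cc(OCOC)cc1O
F5 | step 11 | [3,5-bis(methoxymethoxy)-2-(3-methylbut-2-enyl)phenyl][4-(tert-butyldimethylsilyloxy)-2,6-dihydroxy-3-(3-methylbut-2-enyl)phenyl]methanone | CC(C)=CCc1c(OCOC)cc(OCOC)cc1C(=O)c1c(O)cc(O[Si](C)(C)C(C)(C)C)c(CC=C(C)C)c1O
F6 | step 11 | [3,5-bis(methoxymethoxy)-2-(3-methylbut-2-enyl)phenyl][5-(tert-butyldimethylsilyloxy)-7-hydroxy-2,2-dimethyl-2H-chromen-8-yl]methanone | CC(C)=CCc1c(OCOC)cc(OCOC)cc1C(=O)c1c(O)cc(O[Si](C)(C)C(C)(C)C)c2c1OC(C)(C)C=C2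
F7 | step 11 | [3,5-bis(methoxymethoxy)-2-(3-methylbut-2-enyl)phenyl](5,7-dihydroxy-2,2-dimethyl-2H-chromen-8-yl)methanone | CC(C)=CCc1c(OCOC)cc(OCOC)cc1C(=O)c1c(O)cc(O)c2c1OC(C)(C)C=C2
F8 | step 8 | 2-bromo-4-(3-methylbut-2-enyl)-1,3,5-tris(oxan-2-yloxy)benzene | CC(C)=CCc1c(OC2CCCCO2)c(Br)c(OC2CCCCO2)cc1OC1CCCCO1
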